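All runs come from a simulation with constants of no real substance, and the scatter is random.

At early times both runs hold target and isomer of the product side by side, Monday's run with 11.7% target and 8.4% isomer of the product at 0.250 d. We therefore take equal amounts as the zero of our scale and follow L = ln([target]/[isomer of the product]), the logarithm of the selectivity.

| setting | Saturday's | Monday's | flask |
|---|---|---|---|
| starting material | 1 M | 1 M | 1.0 M |
| coupling partner | 1.7 equiv | 2.5 equiv | 2.50 equiv |
| catalyst | 0.2 mol% | 0.1 mol% | 0.2 mol% |
| remark | run made earlier | run made earlier |  |
| time |  |  | 4.0 d |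

| run | time / d | isomer of the product / % | target / % |
|---|---|---|---|
| Saturday's | 0.500 | 8.4 | 8.1 |
| Saturday's | 0.833 | 11.1 | 6.2 |
| Saturday's | 1.25 | 11.2 | 4.1 |
| Saturday's | 1.67 | 10.9 | 2.3 |
| Saturday's | 2.50 | 9.3 | 1.3 |
| Saturday's | 3.00 | 8.5 | 0.8 |
| Monday's | 0.250 | 8.4 | 11.7 |
| Monday's | 0.833 | 14.0 | 9.3 |
| Monday's | 1.67 | 14.7 | 3.7 |
| Monday's | 2.50 | 13.3 | 1.9 |
| Monday's | 3.00 | 11.3 | 0.9 |

(readings scatter by 0.3 percentage points)



- share of isomer of the product in isomer of the product plus target at 30 min
- share of isomer of the product in isomer of the product plus target at 6.0 h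
- share of isomer of the product in isomer of the product plus target at 4.0 d
- which of isomer of the product and target there is more of at 4.0 d

Saturday's run has the flask's catalyst loading. Between 0.500 d and 1.67 d it reads 1.30 d⁻¹ for the parting rate, the fall of L per day. Monday's run has the flask's partner charge, and at 0.250 d it reads L = 0.331. Monday's run has half the flask's catalyst loading, but as an estimate we take that as the flask's value at 6.0 h, an isomer share of 41.8%. Going back with the parting rate gives 34.8% at 30 min.

Going forward in a straight line gives 98.9% at 4.0 d, and that line is our weak link. Saturday's readings from 1.67 d to 3.00 d part at 0.607 d⁻¹, slower than before. This is a rough reading, with a scatter of 0.3 percentage points on a target reading of 0.8%. So we start again from Monday's L at 1.67 d, continue at this later rate, and commit to 94.2%, with isomer of the product ahead.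

The forecast gives 38%, 43% and 96.8%, with isomer of the product ahead, and calls Monday's early isomer “far too much to have come through target”.

The flask gives 36.6%, 44.4% and 92.3%, and at 4.0 d it holds 9.07% isomer of the product and 0.755% target.

    2 starting material → self-condensation product (k = 0.0422 M⁻¹ h⁻¹)
    target → over-reaction product (k = 0.0234 h⁻¹)
    starting material + coupling partner ⇌ target (K = 0.346 M⁻¹, k = 0.0169 M⁻¹ h⁻¹)
    starting material + coupling partner ⇌ isomer of the product (K = 1.25 M⁻¹, k = 0.00948 M⁻¹ h⁻¹)
    coupling partner → decomposed reagent (k = 0.0544 h⁻¹)
    target + catalyst ⇌ isomer of the product + catalyst, rate k6*[catalyst]*[target] forward; the back reaction follows from the equilibrium constant (k = 9.89 M⁻¹ h⁻¹)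

In this flask, with each step taken net, target is made at 0.324 of the rate at which it is used up at 0.524 d, and at 0.740 of that rate at 4.00 d. From the flask's share at 6.0 h, our parting rate puts the level point at 0.423 d; the flask stands level at 0.406 d.

Now take the same flask with 0.8 mol% catalyst. From its 37.4% at 30 min, our parting rate gives 44.6% at 6.0 h. The computed share is 52.2%, a parting rate of 2.64 d⁻¹, faster than ours.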